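**Retrosynthetic overview**

1. The strategy rests on C7a and C7 of the benzo ring of the 2,3-dihydrobenzofuran: two adjacent arene carbons that both carry oxygen (ring O1 and the 7-hydroxyl), the pattern left when a nucleophile and an electrophile add across a C7a–C7 aryne.
2. Late stage: the E-acrylic acid comes from a C5 aldehyde (Knoevenagel–Doebner), the 7-OH from a C7 pinacol boronate, and the aldehyde and CH2OH from a dioxolane and a trityl ether.
3. Key disconnection: O1–C7a and C7–B are made in one operation from an open-chain 2-fluoroaryl alcohol; the dihydrofuran ring is the only ring formed, both benzene rings being bought.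
4. C2 and C3 come from an Evans syn-aldol of an (arylacetyl)oxazolidinone with veratraldehyde; the arylacetic acid comes from 3-bromo-4-fluorobenzaldehyde by palladium-catalysed zinc enolate coupling.
5. The primary alcohol is carried as a trityl ether, not a silyl ether: a silyl group could shift to the neighbouring lithium alkoxide and free the primary oxygen, which is also three atoms from C7a and would close the wrong ring.

Key step: step 8

Remark: ring positions (C2, C3, C5, C7, C7a) follow the 2,3-dihydro-1-benzofuran numbering of the target, also in the open-chain precursors.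

**Route**

Step 1
Reactants: 1 3-bromo-4-fluorobenzaldehyde
Product: 2 2-(3-bromo-4-fluorophenyl)-1,3-dioxolane
Conditions: ethylene glycol (1.5 equiv), TsOH·H2O (2 mol%), toluene, reflux, Dean–Stark
Reagents that add atoms: ethylene glycol, OCCO
Why: Acid-catalysed acetalisation with azeotropic removal of water masks the aldehyde, which must later survive a zinc enolate, a boron enolate, LiBH4 and t-BuLi.

Step 2
Reactants: 2 2-(3-bromo-4-fluorophenyl)-1,3-dioxolane; 3 ethyl bromoacetate
Product: 5 ethyl 2-[5-(1,3-dioxolan-2-yl)-2-fluorophenyl]acetate, via Reformatsky zinc reagent 4 (not isolated)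
Conditions: 3, zinc dust (TMSCl-activated), THF, 45 °C; then 2, Pd2(dba)3 (2 mol%), XPhos (8 mol%), THF, 60 °C
Reagents that add atoms: none
Why: The Reformatsky-type zinc ester enolate 4 cross-couples with the aryl bromide on zerovalent palladium (Negishi-type α-arylation of an ester) under neutral conditions that leave the acetal and the C–F bond alone.

Step 3
Reactants: 5 ethyl 2-[5-(1,3-dioxolan-2-yl)-2-fluorophenyl]acetate
Product: 6 2-[5-(1,3-dioxolan-2-yl)-2-fluorophenyl]acetic acid
Conditions: LiOH·H2O (1.5 equiv), THF/H2O 3:1, rt; cold 1 M HCl to pH 4, EtOAc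
Reagents that add atoms: lithium hydroxide, [Li+].[OH-]
Why: Saponification of the ethyl ester followed by a brief, cold, two-phase acidification to pH 4 frees the acid while the dioxolane, slow to hydrolyse under those conditions, should survive.

Step 4
Reactants: 6 2-[5-(1,3-dioxolan-2-yl)-2-fluorophenyl]acetic acid; 7 (R)-4-benzyl-2-oxazolidinone
Product: 9 (4R)-4-benzyl-3-{2-[5-(1,3-dioxolan-2-yl)-2-fluorophenyl]acetyl}-1,3-oxazolidin-2-one, via mixed pivalic anhydride 8 (not isolated)
Conditions: PivCl (1.1 equiv), Et3N (2.5 equiv), THF, −20 °C; then 7, LiCl (1.2 equiv), −20 °C → rt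
Reagents that add atoms: none
Why: N-acylation of the oxazolidinone through the mixed pivalic anhydride with LiCl/Et3N activation, the nucleophile taking the unhindered arylacetyl carbonyl, keeps strong acid away from the acetal and strong base away from the acidic benzylic CH2.

Step 5
Reactants: 9 (4R)-4-benzyl-3-{2-[5-(1,3-dioxolan-2-yl)-2-fluorophenyl]acetyl}-1,3-oxazolidin-2-one; 10 veratraldehyde (3,4-dimethoxybenzaldehyde)
Product: 13 (4R)-4-benzyl-3-[(2R,3R)-3-(3,4-dimethoxyphenyl)-2-[5-(1,3-dioxolan-2-yl)-2-fluorophenyl]-3-hydroxypropanoyl]-1,3-oxazolidin-2-one, via Z-boron enolate 11 (not isolated), via boron aldolate 12 (not isolated)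
Conditions: Bu2BOTf (1.15 equiv), i-Pr2NEt (1.3 equiv), CH2Cl2, −78 → 0 °C; 10 (1.2 equiv), −78 → 0 °C; pH 7 buffer, MeOH, 30% H2O2, 0 °C
Reagents that add atoms: none
Why: Evans boron syn-aldol: soft enolisation gives the Z-enolate, which reacts through a closed Zimmerman–Traxler chair with the oxazolidinone carbonyl turned away from the enolate oxygen, so the aldehyde is taken on the enolate face remote from the benzyl group and both centres are set together as (2R,3R) with aryl and hydroxyl syn.

Step 6
Reactants: 13 (4R)-4-benzyl-3-[(2R,3R)-3-(3,4-dimethoxyphenyl)-2-[5-(1,3-dioxolan-2-yl)-2-fluorophenyl]-3-hydroxypropanoyl]-1,3-oxazolidin-2-one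
Product: 14 (1R,2S)-1-(3,4-dimethoxyphenyl)-2-[5-(1,3-dioxolan-2-yl)-2-fluorophenyl]propane-1,3-diol
Conditions: LiBH4 (2 equiv), H2O (1.1 equiv), Et2O/THF, 0 °C
Reagents that add atoms: none
Why: Reductive cleavage of the N-acyloxazolidinone by LiBH4 at the exocyclic carbonyl gives the primary alcohol without touching either stereocentre (the C2 descriptor changes from R to S only because CH2OH ranks below the carbinol carbon).

Step 7
Reactants: 14 (1R,2S)-1-(3,4-dimethoxyphenyl)-2-[5-(1,3-dioxolan-2-yl)-2-fluorophenyl]propane-1,3-diol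
Product: 15 (1R,2S)-1-(3,4-dimethoxyphenyl)-2-[5-(1,3-dioxolan-2-yl)-2-fluorophenyl]-3-(triphenylmethoxy)propan-1-ol
Conditions: TrCl (1.2 equiv), Et3N (2 equiv), DMAP (5 mol%), CH2Cl2, 0 °C → rt
Reagents that add atoms: trityl chloride, ClC(c1ccccc1)(c1ccccc1)c1ccccc1
Why: Tritylation through the trityl cation is selective for the primary hydroxyl on steric grounds and gives an ether that cannot migrate to the neighbouring oxygen and is inert to alkyllithiums.

Step 8
Reactants: 15 (1R,2S)-1-(3,4-dimethoxyphenyl)-2-[5-(1,3-dioxolan-2-yl)-2-fluorophenyl]-3-(triphenylmethoxy)propan-1-ol; 16 2-isopropoxy-4,4,5,5-tetramethyl-1,3,2-dioxaborolane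
Product: 20 2-[(2R,3S)-2-(3,4-dimethoxyphenyl)-5-(1,3-dioxolan-2-yl)-3-[(triphenylmethoxy)methyl]-2,3-dihydro-1-benzofuran-7-yl]-4,4,5,5-tetramethyl-1,3,2-dioxaborolane, via dilithiated fluoroarene 17 (not isolated), via aryne alkoxide 18 (not isolated), via C7 aryllithium 19 (not isolated)
Conditions: t-BuLi (2.4 equiv), THF, −78 °C, 1.5 h; → 0 °C over 2 h; −78 °C, 16 (2.5 equiv), → rt; aq NH4Cl
Reagents that add atoms: none
Why: The first equivalent of t-BuLi makes the lithium alkoxide and the second removes the one hydrogen ortho to fluorine (future C7) to give 17, which on warming loses LiF to the C7a–C7 aryne 18; the alkoxide oxygen then adds in the ring plane at C7a and the resulting C7 aryllithium 19 is captured by borate 16. The closest known reaction types are the anionic benzyne cyclisation of 2-fluoroaryl substrates with electrophilic capture of the new aryllithium, and the trapping of arynes by tethered alcohols to give 7-substituted 2,3-dihydrobenzofurans. The dihydrofuran ring closes in the 5-exo-dig mode, the aryne bond lying outside the new ring. No stereocentre is formed: only the O–H, aryl C–H and aryl C–F bonds change, so C2 and C3 keep the configuration set in step 5 and the syn aldol relation is carried into the trans ring. The step needs one aryne and one addition site; the single hydrogen ortho to fluorine fixes the aryne, the three-atom tether reaches only C7a, and the trityl ether keeps the primary oxygen out of play. The new ortho oxygen should stabilise 19 until boron capture, and the small excess of t-BuLi limits its competing addition to the aryne.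

Step 9
Reactants: 20 2-[(2R,3S)-2-(3,4-dimethoxyphenyl)-5-(1,3-dioxolan-2-yl)-3-[(triphenylmethoxy)methyl]-2,3-dihydro-1-benzofuran-7-yl]-4,4,5,5-tetramethyl-1,3,2-dioxaborolane
Product: 21 (2R,3S)-2-(3,4-dimethoxyphenyl)-5-(1,3-dioxolan-2-yl)-3-[(triphenylmethoxy)methyl]-2,3-dihydro-1-benzofuran-7-ol
Conditions: 30% H2O2 (3 equiv), 1 M NaOH (1.5 equiv), THF, 0 °C → rt; aq Na2S2O3, then NH4Cl
Reagents that add atoms: hydrogen peroxide, OO
Why: Alkaline peroxide oxidation of the aryl boronate proceeds by 1,2-migration of the aryl group from boron to oxygen, so the hydroxyl appears exactly at C7 under basic conditions to which the acetal and trityl ether are stable.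

Step 10
Reactants: 21 (2R,3S)-2-(3,4-dimethoxyphenyl)-5-(1,3-dioxolan-2-yl)-3-[(triphenylmethoxy)methyl]-2,3-dihydro-1-benzofuran-7-ol
Product: 22 (2R,3S)-2-(3,4-dimethoxyphenyl)-7-hydroxy-3-(hydroxymethyl)-2,3-dihydro-1-benzofuran-5-carbaldehyde
Conditions: 1 M HCl (aq)/THF 1:3, rt
Reagents that add atoms: water, O
Why: Acid-catalysed hydrolysis of the dioxolane and solvolysis of the trityl ether through the trityl cation occur in one operation with water as the only nucleophile, and the trans arrangement is the thermodynamically preferred one should C2 ionise reversibly.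

Step 11
Reactants: 22 (2R,3S)-2-(3,4-dimethoxyphenyl)-7-hydroxy-3-(hydroxymethyl)-2,3-dihydro-1-benzofuran-5-carbaldehyde; 23 malonic acid
Product: 25 (2E)-3-[(2R,3S)-2-(3,4-dimethoxyphenyl)-7-hydroxy-3-(hydroxymethyl)-2,3-dihydro-1-benzofuran-5-yl]prop-2-enoic acid, via arylidenemalonic acid 24 (not isolated)
Conditions: 23 (3 equiv), pyridine, piperidine (0.2 equiv), 90 °C; then cold 1 M HCl
Reagents that add atoms: none
Why: Knoevenagel–Doebner condensation: amine-catalysed condensation with malonic acid followed by decarboxylation in hot pyridine gives the conjugated acid with the E geometry that places aryl and carboxyl trans.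

**Compound list**

1 | 3-bromo-4-fluorobenzaldehyde | O=Cc1ccc(F)c(Br)c1 | starting material
2 | 2-(3-bromo-4-fluorophenyl)-1,3-dioxolane | Fc1ccc(C2OCCO2)cc1Br | intermediate
3 | ethyl bromoacetate | CCOC(=O)CBr | starting material
4 | bromo(2-ethoxy-2-oxoethyl)zinc | CCOC(=O)C[Zn]Br | intermediate
5 | ethyl 2-[5-(1,3-dioxolan-2-yl)-2-fluorophenyl]acetate | CCOC(=O)Cc1cc(C2OCCO2)ccc1F | intermediate
6 | 2-[5-(1,3-dioxolan-2-yl)-2-fluorophenyl]acetic acid | OC(=O)Cc1cc(C2OCCO2)ccc1F | intermediate
7 | (R)-4-benzyl-2-oxazolidinone | O=C1N[C@H](Cc2ccccc2)CO1 | starting material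
8 | 2-[5-(1,3-dioxolan-2-yl)-2-fluorophenyl]acetic pivalic anhydride | CC(C)(C)C(=O)OC(=O)Cc1cc(C2OCCO2)ccc1F | intermediate
9 | (4R)-4-benzyl-3-{2-[5-(1,3-dioxolan-2-yl)-2-fluorophenyl]acetyl}-1,3-oxazolidin-2-one | O=C1N(C(=O)Cc2cc(C3OCCO3)ccc2F)[C@H](Cc2ccccc2)CO1 | intermediate
10 | veratraldehyde (3,4-dimethoxybenzaldehyde) | COc1ccc(C=O)cc1OC | starting material
11 | Z-dibutylboron enolate of 9 (O–B and aryl cis) | O=C1N(/C(OB(CCCC)CCCC)=C/c2cc(C3OCCO3)ccc2F)[C@H](Cc2ccccc2)CO1 | intermediate
12 | O-dibutylboryl aldolate of 13 | COc1ccc([C@H](OB(CCCC)CCCC)[C@H](C(=O)N2C(=O)OC[C@H]2Cc2ccccc2)c2cc(C3OCCO3)ccc2F)cc1OC | intermediate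
13 | (4R)-4-benzyl-3-[(2R,3R)-3-(3,4-dimethoxyphenyl)-2-[5-(1,3-dioxolan-2-yl)-2-fluorophenyl]-3-hydroxypropanoyl]-1,3-oxazolidin-2-one | COc1ccc([C@H](O)[C@H](C(=O)N2C(=O)OC[C@H]2Cc2ccccc2)c2cc(C3OCCO3)ccc2F)cc1OC | intermediate
14 | (1R,2S)-1-(3,4-dimethoxyphenyl)-2-[5-(1,3-dioxolan-2-yl)-2-fluorophenyl]propane-1,3-diol | COc1ccc([C@H](O)[C@H](CO)c2cc(C3OCCO3)ccc2F)cc1OC | intermediate
15 | (1R,2S)-1-(3,4-dimethoxyphenyl)-2-[5-(1,3-dioxolan-2-yl)-2-fluorophenyl]-3-(triphenylmethoxy)propan-1-ol | COc1ccc([C@H](O)[C@H](COC(c2ccccc2)(c2ccccc2)c2ccccc2)c2cc(C3OCCO3)ccc2F)cc1OC | intermediate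
16 | 2-isopropoxy-4,4,5,5-tetramethyl-1,3,2-dioxaborolane | CC(C)OB1OC(C)(C)C(C)(C)O1 | starting material
17 | lithium alkoxide of 15 lithiated at the arene carbon ortho to fluorine | COc1ccc([C@H](O[Li])[C@H](COC(c2ccccc2)(c2ccccc2)c2ccccc2)c2cc(C3OCCO3)cc([Li])c2F)cc1OC | intermediate
18 | lithium alkoxide bearing the C7a–C7 aryne (2,3-didehydroaryl) | COc1ccc([C@H](O[Li])[C@H](COC(c2ccccc2)(c2ccccc2)c2ccccc2)C2=CC(C3OCCO3)=CC#C2)cc1OC | intermediate
19 | [(2R,3S)-2-(3,4-dimethoxyphenyl)-5-(1,3-dioxolan-2-yl)-3-[(triphenylmethoxy)methyl]-2,3-dihydro-1-benzofuran-7-yl]lithium | COc1ccc([C@@H]2Oc3c([Li])cc(C4OCCO4)cc3[C@H]2COC(c2ccccc2)(c2ccccc2)c2ccccc2)cc1OC | intermediate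
20 | 2-[(2R,3S)-2-(3,4-dimethoxyphenyl)-5-(1,3-dioxolan-2-yl)-3-[(triphenylmethoxy)methyl]-2,3-dihydro-1-benzofuran-7-yl]-4,4,5,5-tetramethyl-1,3,2-dioxaborolane | COc1ccc([C@@H]2Oc3c(B4OC(C)(C)C(C)(C)O4)cc(C4OCCO4)cc3[C@H]2COC(c2ccccc2)(c2ccccc2)c2ccccc2)cc1OC | intermediate
21 | (2R,3S)-2-(3,4-dimethoxyphenyl)-5-(1,3-dioxolan-2-yl)-3-[(triphenylmethoxy)methyl]-2,3-dihydro-1-benzofuran-7-ol | COc1ccc([C@@H]2Oc3c(O)cc(C4OCCO4)cc3[C@H]2COC(c2ccccc2)(c2ccccc2)c2ccccc2)cc1OC | intermediate
22 | (2R,3S)-2-(3,4-dimethoxyphenyl)-7-hydroxy-3-(hydroxymethyl)-2,3-dihydro-1-benzofuran-5-carbaldehyde | COc1ccc([C@@H]2Oc3c(O)cc(C=O)cc3[C@H]2CO)cc1OC | intermediate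
23 | malonic acid | OC(=O)CC(=O)O | starting material
24 | 2-{[(2R,3S)-2-(3,4-dimethoxyphenyl)-7-hydroxy-3-(hydroxymethyl)-2,3-dihydro-1-benzofuran-5-yl]methylidene}propanedioic acid | COc1ccc([C@@H]2Oc3c(O)cc(C=C(C(=O)O)C(=O)O)cc3[C@H]2CO)cc1OC | intermediate
25 | (2E)-3-[(2R,3S)-2-(3,4-dimethoxyphenyl)-7-hydroxy-3-(hydroxymethyl)-2,3-dihydro-1-benzofuran-5-yl]prop-2-enoic acid | COc1ccc([C@@H]2Oc3c(O)cc(/C=C/C(=O)O)cc3[C@H]2CO)cc1OC | target

**Step count**

Total steps: 11. Longest linear sequence: 11 steps (from 1; compounds 3, 7, 10, 16 and 23 are used as bought).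

**Steps most likely to fail**

Step 8. Once LiF is lost, the aryne may be taken by residual t-BuLi or by a second aryllithium faster than by the hindered lithium alkoxide. Metalation may also stray to the benzylic C–H or the acetal C–H, so that ring closure and boron capture do not run cleanly. The fallback sets out from 15 and returns at 22. It makes the O1–C7a bond by addition–elimination at the fluorine-bearing carbon, activated by the para aldehyde, instead of through an aryne, and puts the C7 oxygen in first by a cold ortho-metalation that never reaches the aryne.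
- Compound 15 would be lithiated as in step 8 but held at −78 °C, so that 17 is intercepted there by 16 to give the open-chain pinacol boronate F1.
- H2O2/NaOH would give the fluorophenol F2.
- MOMCl/K2CO3 in acetone would cap the phenol only, giving the MOM ether F3.
- PPTS in wet acetone would exchange off the dioxolane, which hydrolyses far faster than the trityl or MOM ether, giving the fluoro aldehyde F4.
- KOt-Bu in THF at 0 °C would close the ring by intramolecular displacement of fluoride to give the MOM-protected dihydrobenzofuran aldehyde F5, with both stereocentres untouched.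
- 2 M HCl in THF/MeOH would remove the MOM and trityl groups and deliver 22.

Step 2. The zinc ester enolate may self-condense or transmetalate slowly, so that the aryl bromide is reduced or homocoupled instead of coupled. The fallback sets out from 2 and returns at 5, replacing the zinc enolate by a stabilised malonate nucleophile. Diethyl malonate with Pd(OAc)2, P(t-Bu)3·HBF4 and K3PO4 in toluene at 100 °C would give the diethyl arylmalonate F6. Krapcho dealkoxycarbonylation (LiCl, H2O, DMSO, 140 °C), neutral enough to spare the acetal, would then return ester 5.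

Step 11. At the temperature needed for decarboxylation the free primary alcohol may be acylated by malonic acid, or the electron-rich phenol may degrade in hot amine base and the condensation stall. The fallback sets out from 22 and returns at 25, using phosphorus ylide olefination instead of condensation–decarboxylation. Ethyl (triphenylphosphoranylidene)acetate in toluene at 60 °C, which tolerates the free phenol and alcohol, would give the E-configured ethyl ester F7. LiOH in THF/H2O at rt followed by dilute HCl would then give 25.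

**Further compounds**

F1 | step 8 | (1R,2S)-1-(3,4-dimethoxyphenyl)-2-[5-(1,3-dioxolan-2-yl)-2-fluoro-3-(4,4,5,5-tetramethyl-1,3,2-dioxaborolan-2-yl)phenyl]-3-(triphenylmethoxy)propan-1-ol | COc1ccc([C@H](O)[C@H](COC(c2ccccc2)(c2ccccc2)c2ccccc2)c2cc(C3OCCO3)cc(B3OC(C)(C)C(C)(C)O3)c2F)cc1OC
F2 | step 8 | (1R,2S)-1-(3,4-dimethoxyphenyl)-2-[5-(1,3-dioxolan-2-yl)-2-fluoro-3-hydroxyphenyl]-3-(triphenylmethoxy)propan-1-ol | COc1ccc([C@H](O)[C@H](COC(c2ccccc2)(c2ccccc2)c2ccccc2)c2cc(C3OCCO3)cc(O)c2F)cc1OC
F3 | step 8 | (1R,2S)-1-(3,4-dimethoxyphenyl)-2-[5-(1,3-dioxolan-2-yl)-2-fluoro-3-(methoxymethoxy)phenyl]-3-(triphenylmethoxy)propan-1-ol | COc1ccc([C@H](O)[C@H](COC(c2ccccc2)(c2ccccc2)c2ccccc2)c2cc(C3OCCO3)cc(OCOC)c2F)cc1OC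
F4 | step 8 | 3-[(1R,2S)-1-(3,4-dimethoxyphenyl)-1-hydroxy-3-(triphenylmethoxy)propan-2-yl]-4-fluoro-5-(methoxymethoxy)benzaldehyde | COc1ccc([C@H](O)[C@H](COC(c2ccccc2)(c2ccccc2)c2ccccc2)c2cc(C=O)cc(OCOC)c2F)cc1OC
F5 | step 8 | (2R,3S)-2-(3,4-dimethoxyphenyl)-7-(methoxymethoxy)-3-[(triphenylmethoxy)methyl]-2,3-dihydro-1-benzofuran-5-carbaldehyde | COc1ccc([C@@H]2Oc3c(OCOC)cc(C=O)cc3[C@H]2COC(c2ccccc2)(c2ccccc2)c2ccccc2)cc1OC
F6 | step 2 | diethyl 2-[5-(1,3-dioxolan-2-yl)-2-fluorophenyl]propanedioate | CCOC(=O)C(C(=O)OCC)c1cc(C2OCCO2)ccc1F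
F7 | step 11 | ethyl (2E)-3-[(2R,3S)-2-(3,4-dimethoxyphenyl)-7-hydroxy-3-(hydroxymethyl)-2,3-dihydro-1-benzofuran-5-yl]prop-2-enoate | COc1ccc([C@@H]2Oc3c(O)cc(/C=C/C(=O)OCC)cc3[C@H]2CO)cc1OC
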